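**Assumption:** the SMILES is read as (5S,6S,8R,9R,10S,13R), i.e. 6α-angeloyloxy-sclareol. Labdane numbering is used throughout, and every decalin intermediate keeps the sclareolide configuration (5α-H, 9α-H with the C9 chain β, 10β-CH3).

## Retrosynthetic overview

1. Target 20 ⇒ triol 16 (6α-hydroxysclareol) + angelic acid: acylation of the only secondary hydroxyl.
2. 16 ⇒ 7α,8α-epoxy-6-ketone 14 ⇒ enone 13 ⇒ Δ7 alkene 12: C6–O by allylic oxidation, C8–O(α) put back by nucleophilic epoxidation and SmI2.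
3. 12 ⇒ C12–C13 (key bond): primary boronate 5 + lithiated (S)-but-3-en-2-yl carbamate 9, an α-oxygenated carbanion (the carbinol/carbonyl carbon used with reversed polarity); the 1,2-metallate shift sets C13 (R).
4. 5 ⇒ (+)-sclareolide 1 by eliminative lactone opening, reduction, iodination and borylation.
5. No ring is formed: the trans-decalin (C5, C9, C10) is bought with 1; only its lactone ring is opened.

## Route

Step 1
Reactants: 1 (+)-sclareolide
Product: 2 methyl 13,14,15,16-tetranorlabd-7-en-12-oate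
Conditions: conc. H2SO4 (0.3 equiv), MeOH, reflux; AgNO3–SiO2 chromatography; Δ8(9)/Δ8(17) isomers re-equilibrated under the same conditions
Reagents that add atoms: methanol (CO)
Why: Acid-catalysed AAL1 opening of the tertiary lactone C8–O bond, E1 loss of the axial 7α-H and Fischer esterification give the Δ7 ester together with its Δ8(9)/Δ8(17) isomers (the Δ8(9) isomer may well dominate at equilibrium, hence separation and recycling); C5, C9 and C10 are carried over unchanged from 1.

Step 2
Reactants: 2 methyl 13,14,15,16-tetranorlabd-7-en-12-oate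
Product: 3 13,14,15,16-tetranorlabd-7-en-12-ol
Conditions: LiAlH4, THF, 0 °C → rt
Reagents that add atoms: none
Why: Hydride reduction of the ester to the primary alcohol; the trisubstituted alkene and all stereocentres are untouched.

Step 3
Reactants: 3 13,14,15,16-tetranorlabd-7-en-12-ol
Product: 4 12-iodo-13,14,15,16-tetranorlabd-7-ene
Conditions: I2, PPh3, imidazole, CH2Cl2, 0 °C → rt
Reagents that add atoms: iodine (II)
Why: Appel iodination of an unhindered primary alcohol under neutral conditions; no stereocentre is involved.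

Step 4
Reactants: 4 12-iodo-13,14,15,16-tetranorlabd-7-ene
Product: 5 pinacol (13,14,15,16-tetranorlabd-7-en-12-yl)boronate
Conditions: B2pin2, CuI (10 mol %), PPh3 (13 mol %), LiOMe, DMF, rt
Reagents that add atoms: bis(pinacolato)diboron (CC1(C)OB(OC1(C)C)B1OC(C)(C)C(C)(C)O1)
Why: Copper-catalysed borylation of a primary alkyl iodide; the remote trisubstituted alkene does not interfere and no stereocentre is touched.

Step 5
Reactants: 6 (S)-but-3-en-2-ol, 7 N,N-diisopropylcarbamoyl chloride
Product: 8 (S)-but-3-en-2-yl N,N-diisopropylcarbamate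
Conditions: Et3N, DMAP (cat.), toluene, reflux
Reagents that add atoms: none
Why: O-carbamoylation of the secondary alcohol; the C–O bond is not broken, so the (S) configuration is retained.

Step 6
Reactants: 8 (S)-but-3-en-2-yl N,N-diisopropylcarbamate, 5 pinacol (13,14,15,16-tetranorlabd-7-en-12-yl)boronate
Product: 12 (13R)-labda-7,14-dien-13-ol, via lithiated carbamate 9 (not isolated), via lithium boronate complex 10 (not isolated), via tertiary allylic boronic ester 11 (not isolated)
Conditions: 8, s-BuLi, TMEDA, Et2O, −78 °C; then 5, −78 °C → rt; then NaOH, H2O2, THF, 0 °C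
Reagents that add atoms: hydrogen peroxide (OO)
Why: Hoppe–Aggarwal lithiation–borylation: s-BuLi removes the allylic α-oxy proton of 8 with retention to give the α-carbamoyloxy allyllithium 9 (the carbinol carbon used as a carbanion), which is borylated at the α-carbon with retention; anti 1,2-migration of C12 from boron with loss of the carbamate and retentive B→O oxidation give net replacement of H by C12 with retention, so (S)-8 gives (13R)-12.

Step 7
Reactants: 12 (13R)-labda-7,14-dien-13-ol
Product: 13 (13R)-13-hydroxylabda-7,14-dien-6-one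
Conditions: Rh2(cap)4 (1 mol %), t-BuOOH (5 equiv), K2CO3, CH2Cl2, rt
Reagents that add atoms: tert-butyl hydroperoxide (CC(C)(C)OO)
Why: Doyle dirhodium caprolactamate/TBHP allylic oxidation: the peroxyl radical abstracts a C6–H next to the CH= end of the trisubstituted alkene and the mixed peroxide collapses to the conjugated 6-oxo-Δ7 enone; the vinyl carbinol has no allylic or carbinol hydrogen to lose and no stereocentre is formed.

Step 8
Reactants: 13 (13R)-13-hydroxylabda-7,14-dien-6-one
Product: 14 (13R)-7α,8α-epoxy-13-hydroxylabd-14-en-6-one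
Conditions: 30% H2O2, NaOH (cat.), MeOH, 0 °C → rt
Reagents that add atoms: hydrogen peroxide (OO)
Why: Weitz–Scheffer nucleophilic epoxidation: HOO− adds to C8 from the α-face (the β-face is shielded by the axial C10 methyl) and the enolate closes the 7α,8α-epoxide, which fixes C8 (α-oxygen, β-methyl); the isolated vinyl group is inert to alkaline peroxide.

Step 9
Reactants: 14 (13R)-7α,8α-epoxy-13-hydroxylabd-14-en-6-one
Product: 16 (13R)-labd-14-ene-6α,8α,13-triol, via β-hydroxy ketone 15 (not isolated)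
Conditions: SmI2 (5 equiv), THF–MeOH (4:1), −90 °C → 0 °C
Reagents that add atoms: none
Why: Molander-type SmI2 cleavage of the Cα–O bond of the α,β-epoxy ketone keeps the C8–O bond (8α-OH) and gives β-hydroxy ketone 15; its chelated samarium ketyl is then reduced and protonated so that oxygen takes the equatorial 6α position (the axial 6β site faces the 4β-, 8β- and 10β-methyls), setting C6 (S).

Step 10
Reactants: 16 (13R)-labd-14-ene-6α,8α,13-triol, 17 angelic acid, 18 2,4,6-trichlorobenzoyl chloride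
Product: 20 (13R)-6α-angeloyloxylabd-14-ene-8α,13-diol, via angelic trichlorobenzoic anhydride 19 (not isolated)
Conditions: 17, 18, Et3N, toluene, rt; then 16, 80 °C
Reagents that add atoms: none
Why: Yamaguchi-type mixed-anhydride esterification: only the secondary equatorial 6α-OH is acylated (8-OH and 13-OH are tertiary) and the DMAP-free conditions avoid angelate-to-tiglate isomerisation; no stereocentre is touched.

## Compound list

1 | (+)-sclareolide, (3aR,5aS,9aS,9bR)-3a,6,6,9a-tetramethyldecahydronaphtho[2,1-b]furan-2-one | O=C1C[C@@H]2[C@@]3(C)CCCC(C)(C)[C@@H]3CC[C@@]2(C)O1 | starting material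
2 | methyl 13,14,15,16-tetranorlabd-7-en-12-oate (5α-H, 9α-H, 10β-Me) | COC(=O)C[C@@H]1[C@@]2(C)CCCC(C)(C)[C@@H]2CC=C1C | intermediate
3 | 13,14,15,16-tetranorlabd-7-en-12-ol (5α-H, 9α-H, 10β-Me) | OCC[C@@H]1[C@@]2(C)CCCC(C)(C)[C@@H]2CC=C1C | intermediate
4 | 12-iodo-13,14,15,16-tetranorlabd-7-ene (5α-H, 9α-H, 10β-Me) | ICC[C@@H]1[C@@]2(C)CCCC(C)(C)[C@@H]2CC=C1C | intermediate
5 | pinacol (13,14,15,16-tetranorlabd-7-en-12-yl)boronate (5α-H, 9α-H, 10β-Me) | CC1(C)OB(CC[C@@H]2[C@@]3(C)CCCC(C)(C)[C@@H]3CC=C2C)OC1(C)C | intermediate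
6 | (S)-but-3-en-2-ol | C[C@H](O)C=C | starting material
7 | N,N-diisopropylcarbamoyl chloride | CC(C)N(C(C)C)C(=O)Cl | starting material
8 | (S)-but-3-en-2-yl N,N-diisopropylcarbamate | C[C@H](OC(=O)N(C(C)C)C(C)C)C=C | intermediate
9 | (S)-2-lithiobut-3-en-2-yl N,N-diisopropylcarbamate (Li in the place of the carbinol H of 8) | C[C@]([Li])(OC(=O)N(C(C)C)C(C)C)C=C | intermediate
10 | lithium boronate complex of 9 and 5 (tetracoordinate boron carrying pinacolate, C12 and the carbamoyloxy-bearing C13) | [Li+].C=C[C@](C)(OC(=O)N(C(C)C)C(C)C)[B-]1(CC[C@@H]2[C@@]3(C)CCCC(C)(C)[C@@H]3CC=C2C)OC(C)(C)C(C)(C)O1 | intermediate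
11 | pinacol labda-7,14-dien-13-ylboronate (boron in the position later taken by the 13-OH) | C=C[C@](C)(B1OC(C)(C)C(C)(C)O1)CC[C@@H]2[C@@]3(C)CCCC(C)(C)[C@@H]3CC=C2C | intermediate
12 | (13R)-labda-7,14-dien-13-ol | C=C[C@](C)(O)CC[C@@H]1[C@@]2(C)CCCC(C)(C)[C@@H]2CC=C1C | intermediate
13 | (13R)-13-hydroxylabda-7,14-dien-6-one | C=C[C@](C)(O)CC[C@@H]1[C@@]2(C)CCCC(C)(C)[C@@H]2C(=O)C=C1C | intermediate
14 | (13R)-7α,8α-epoxy-13-hydroxylabd-14-en-6-one | C=C[C@](C)(O)CC[C@@H]1[C@@]2(C)CCCC(C)(C)[C@@H]2C(=O)[C@H]3O[C@@]13C | intermediate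
15 | (13R)-8α,13-dihydroxylabd-14-en-6-one | C=C[C@](C)(O)CC[C@@H]1[C@@]2(C)CCCC(C)(C)[C@@H]2C(=O)C[C@@]1(C)O | intermediate
16 | (13R)-labd-14-ene-6α,8α,13-triol (6α-hydroxysclareol; 6S,8R) | C=C[C@](C)(O)CC[C@@H]1[C@@]2(C)CCCC(C)(C)[C@@H]2[C@@H](O)C[C@@]1(C)O | intermediate
17 | angelic acid, (Z)-2-methylbut-2-enoic acid | C/C=C(/C)C(=O)O | starting material
18 | 2,4,6-trichlorobenzoyl chloride | O=C(Cl)c1c(Cl)cc(Cl)cc1Cl | starting material
19 | angelic 2,4,6-trichlorobenzoic anhydride | C/C=C(/C)C(=O)OC(=O)c1c(Cl)cc(Cl)cc1Cl | intermediate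
20 | (13R)-6α-angeloyloxylabd-14-ene-8α,13-diol, (5S,6S,8R,9R,10S,13R) | C=C[C@](C)(O)CC[C@@H]1[C@@]2(C)CCCC(C)(C)[C@@H]2[C@@H](OC(=O)/C(C)=C\C)C[C@@]1(C)O | target

## Step count and risks

Total step count: 10 (steps 1–10). Longest linear sequence: 9 (steps 1, 2, 3, 4, 6, 7, 8, 9, 10); step 5 is a one-step side branch.

**Steps most likely to fail**

- **Step 1 (regiochemistry of the elimination).** The E1 opening gives Δ7, Δ8(9) and Δ8(17) esters, and 2 may be only a minor part of the equilibrium mixture. Fallback, setting out from 1 and returning at 2: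
  - Open 1 with KOH in aqueous MeOH to potassium 8α-hydroxy-13,14,15,16-tetranorlabdan-12-oate F1.
  - Methylate in the same flask (MeI, DMF) to methyl 8α-hydroxy-13,14,15,16-tetranorlabdan-12-oate F2.
  - Dehydrate under E2 control (SOCl2, pyridine, CH2Cl2, −78 °C; only the C17 hydrogens are anti to the equatorial leaving group) to the exocyclic alkene methyl 13,14,15,16-tetranorlabd-8(17)-en-12-oate F3.
  - Isomerise F3 with RhCl3·3H2O in refluxing EtOH (allyl-hydride pathway through the unhindered C7–H, not the tertiary C9–H) to 2.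

- **Step 6 (key C12–C13 coupling).** Possible failures are γ- instead of α-borylation of the 1-methylallyllithium, loss of its configuration, or a sluggish 1,2-shift to the tertiary centre. If borylation went with inversion, the (R)-carbamate would be needed instead. Fallback, setting out from 4 and returning at 12:
  - Deprotonate 2-methyl-1,3-dithiane (n-BuLi, THF, −30 °C) to the acyl-anion equivalent 2-lithio-2-methyl-1,3-dithiane F4.
  - Alkylate it with iodide 4 to 2-methyl-2-(13,14,15,16-tetranorlabd-7-en-12-yl)-1,3-dithiane F5.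
  - Unmask with I2, NaHCO3 in aqueous acetone to 14,15-dinorlabd-7-en-13-one F6.
  - Add CH2=CHMgBr/CeCl3 (THF, −78 °C). This is not stereoselective at C13, so 12 is separated by chromatography from its epimer (13S)-labda-7,14-dien-13-ol F7.

- **Step 7 (allylic oxidation).** The tertiary allylic C9–H could be abstracted instead of C6–H (giving a 7-oxo-Δ8 enone), and the vinyl carbinol may not survive peroxyl-radical conditions. Fallback, setting out from 12 and returning at 13:
  - Silylate the tertiary carbinol (TESOTf, 2,6-lutidine, CH2Cl2, −78 °C) to (13R)-13-(triethylsilyloxy)labda-7,14-diene F8.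
  - Oxidise C6 with stoichiometric Cr(VI) (CrO3·3,5-dimethylpyrazole, CH2Cl2, −20 °C), which can no longer trigger an oxidative allylic transposition of the side chain, to (13R)-13-(triethylsilyloxy)labda-7,14-dien-6-one F9.
  - Remove the silyl group (TBAF, THF) to give 13.

## Further compounds

F1 | step 1 | potassium 8α-hydroxy-13,14,15,16-tetranorlabdan-12-oate | [K+].[O-]C(=O)C[C@@H]1[C@@]2(C)CCCC(C)(C)[C@@H]2CC[C@@]1(C)O
F2 | step 1 | methyl 8α-hydroxy-13,14,15,16-tetranorlabdan-12-oate | COC(=O)C[C@@H]1[C@@]2(C)CCCC(C)(C)[C@@H]2CC[C@@]1(C)O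
F3 | step 1 | methyl 13,14,15,16-tetranorlabd-8(17)-en-12-oate | COC(=O)C[C@@H]1[C@@]2(C)CCCC(C)(C)[C@@H]2CCC1=C
F4 | step 6 | 2-lithio-2-methyl-1,3-dithiane | [Li]C1(C)SCCCS1
F5 | step 6 | 2-methyl-2-(13,14,15,16-tetranorlabd-7-en-12-yl)-1,3-dithiane | CC1(CC[C@@H]2[C@@]3(C)CCCC(C)(C)[C@@H]3CC=C2C)SCCCS1
F6 | step 6 | 14,15-dinorlabd-7-en-13-one | CC(=O)CC[C@@H]1[C@@]2(C)CCCC(C)(C)[C@@H]2CC=C1C
F7 | step 6 | (13S)-labda-7,14-dien-13-ol | C=C[C@@](C)(O)CC[C@@H]1[C@@]2(C)CCCC(C)(C)[C@@H]2CC=C1C
F8 | step 7 | (13R)-13-(triethylsilyloxy)labda-7,14-diene | C=C[C@](C)(O[Si](CC)(CC)CC)CC[C@@H]1[C@@]2(C)CCCC(C)(C)[C@@H]2CC=C1C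
F9 | step 7 | (13R)-13-(triethylsilyloxy)labda-7,14-dien-6-one | C=C[C@](C)(O[Si](CC)(CC)CC)CC[C@@H]1[C@@]2(C)CCCC(C)(C)[C@@H]2C(=O)C=C1C
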